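Disconnection: the aryl ether bond O1–C7a of the dihydrobenzofuran. In the precursor, C7a of the benzo ring (ring B) carries a nitro group that is flanked by the C7 methoxy group and the C3a side chain and lies para to a nitrile on C5, the carbon that later bears the lactone CH2. The nitro group first lets the C3a acetate arm in by vicarious substitution. An Evans syn-aldol then sets C2 and C3 in an open chain. In the key step the C2 alkoxide displaces nitrite at C7a (intramolecular SNAr), closing the trans-dihydrobenzofuran without touching a stereocentre. The nitrile is then grown into the trans-dibenzylbutyrolactone.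

Key step: step 7

Remark: the benzofuran unit is numbered O1, C2, C3, C3a, C4 to C7, C7a; 3-methoxy-4-nitrobenzonitrile (1) is taken as a catalogue compound.

Step 1
Reactants: 1 3-methoxy-4-nitrobenzonitrile; 2 tert-butyl chloroacetate
Product: 5 tert-butyl 2-(5-cyano-3-methoxy-2-nitrophenyl)acetate, via potassium σH adduct 3 (not isolated), via potassium nitrobenzylic anion 4 (not isolated)
Conditions: KOt-Bu (2.5 equiv), DMF, −40 °C; then aq. HCl
Reagents that add atoms: none
Why: Vicarious nucleophilic substitution of hydrogen: the chloroester carbanion should add at C5, the only hydrogen-bearing position ortho or para to the nitro group, and base-induced loss of HCl from the σH adduct gives the nitrobenzylic anion that is protonated on work-up.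

Step 2
Reactants: 5 tert-butyl 2-(5-cyano-3-methoxy-2-nitrophenyl)acetate
Product: 6 2-(5-cyano-3-methoxy-2-nitrophenyl)acetic acid
Conditions: CF3CO2H, CH2Cl2, rt
Reagents that add atoms: none
Why: Acidolysis of the tert-butyl ester by loss of the tert-butyl group as isobutene leaves nitrile, nitro group and aryl ether untouched.

Step 3
Reactants: 6 2-(5-cyano-3-methoxy-2-nitrophenyl)acetic acid; 7 (S)-4-benzyl-1,3-oxazolidin-2-one
Product: 9 (4S)-4-benzyl-3-[2-(5-cyano-3-methoxy-2-nitrophenyl)acetyl]-1,3-oxazolidin-2-one, via mixed pivalic anhydride 8 (not isolated)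
Conditions: t-BuCOCl, Et3N, THF, −20 °C; then 7, LiCl, rt
Reagents that add atoms: none
Why: N-acylation of the oxazolidinone through the mixed anhydride under LiCl/Et3N activation needs no strong base, so the acidic nitrobenzylic CH2 is not disturbed.

Step 4
Reactants: 9 the N-arylacetyl oxazolidinone; 10 4-benzyloxy-3-methoxybenzaldehyde
Product: 13 (4S)-4-benzyl-3-[(2S,3S)-3-(4-benzyloxy-3-methoxyphenyl)-2-(5-cyano-3-methoxy-2-nitrophenyl)-3-hydroxypropanoyl]-1,3-oxazolidin-2-one, via Z dibutylboron enolate 11 (not isolated), via dibutylboron aldolate 12 (not isolated)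
Conditions: Bu2BOTf, i-Pr2NEt, CH2Cl2, −78 → 0 °C; then 10, −78 → 0 °C; pH 7 buffer, MeOH
Reagents that add atoms: none
Why: Evans syn-aldol reaction: the Z boron enolate reacts through a closed chair transition state on the face away from the auxiliary benzyl group, which should set both new stereocentres as 2S,3S (the future C3 and C2 of the dihydrobenzofuran).

Step 5
Reactants: 13 the syn-aldol adduct
Product: 15 3-[(1S,2R)-1-(4-benzyloxy-3-methoxyphenyl)-1,3-dihydroxypropan-2-yl]-5-methoxy-4-nitrobenzonitrile, via hydroxy aldehyde 14 (not isolated)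
Conditions: LiBH4, MeOH (1 equiv), THF, 0 °C
Reagents that add atoms: none
Why: Reductive cleavage of the N-acyl oxazolidinone by borohydride gives the primary alcohol and the recoverable auxiliary, while nitro group and nitrile should survive at 0 °C and no stereocentre is touched.

Step 6
Reactants: 15 the 1,3-diol
Product: 16 3-[(1S,2R)-3-benzyloxy-1-(4-benzyloxy-3-methoxyphenyl)-1-hydroxypropan-2-yl]-5-methoxy-4-nitrobenzonitrile
Conditions: BnBr (1.1 equiv), Ag2O, CH2Cl2, rt
Reagents that add atoms: benzyl bromide, BrCc1ccccc1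
Why: Silver-oxide-mediated Williamson etherification should take the unhindered primary hydroxyl only, and because no free alkoxide is made the nitro group is not displaced at this stage.

Step 7
Reactants: 16 the nitro alcohol with the primary oxygen capped as benzyl ether
Product: 19 (2S,3R)-2-(4-benzyloxy-3-methoxyphenyl)-3-(benzyloxymethyl)-7-methoxy-2,3-dihydro-1-benzofuran-5-carbonitrile, via caesium alkoxide 17 (not isolated), via Meisenheimer adduct 18 (not isolated)
Conditions: Cs2CO3, DMF, rt → 50 °C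
Reagents that add atoms: none
Why: Cs2CO3 reversibly forms alkoxide 17, which adds to the nitro-bearing carbon (the future C7a) to give Meisenheimer adduct 18, whose charge is taken up by the para nitrile, and loss of nitrite restores the arene (intramolecular SNAr, a denitrocyclisation). The closest known reaction type is the displacement of activated aromatic nitro groups by alkoxides, inter- and intramolecular. The five-membered ring closes in the 5-exo-trig mode. No stereocentre is formed: the C2–O and C3–C bonds are not touched, so the syn relationship from step 4 should be carried over as the trans-2,3 arrangement with 2S,3R configuration. The step needs attack by the secondary oxygen only and no epimerisation at the nitrobenzylic C–H; the first is secured by the benzyl cap on the primary oxygen, which cannot migrate, the second by the weak carbonate base and by a nitro group that its two ortho neighbours twist out of the ring plane, which makes it a good leaving group and a poor carbanion stabiliser.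

Step 8
Reactants: 19 the dihydrobenzofuran-5-carbonitrile
Product: 21 (2S,3R)-2-(4-benzyloxy-3-methoxyphenyl)-3-(benzyloxymethyl)-7-methoxy-2,3-dihydro-1-benzofuran-5-carbaldehyde, via N-aluminio imine 20 (not isolated)
Conditions: i-Bu2AlH, toluene, −78 °C; then 1 M HCl
Reagents that add atoms: water, O
Why: Partial reduction of the nitrile by i-Bu2AlH stops at the N-aluminio imine, which is hydrolysed to the aldehyde on acidic work-up.

Step 9
Reactants: 21 the dihydrobenzofuran-5-carbaldehyde; 22 dimethyl succinate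
Product: 24 (E)-4-[(2S,3R)-2-(4-benzyloxy-3-methoxyphenyl)-3-(benzyloxymethyl)-7-methoxy-2,3-dihydro-1-benzofuran-5-yl]-3-(methoxycarbonyl)but-3-enoic acid, via paraconate lactone 23 (not isolated)
Conditions: LiOMe, MeOH, reflux; then aq. HCl
Reagents that add atoms: none
Why: Stobbe condensation: aldol addition of the succinate enolate, lactonisation to paraconate 23 and E1cB ring opening should give the E half-ester with the free acid on the CH2 arm.

Step 10
Reactants: 24 the E itaconate half-ester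
Product: 25 (3R)-4-[(2S,3R)-2-(4-benzyloxy-3-methoxyphenyl)-3-(benzyloxymethyl)-7-methoxy-2,3-dihydro-1-benzofuran-5-yl]-3-(methoxycarbonyl)butanoic acid
Conditions: H2 (5 bar), [Rh(cod)((S,S)-Et-DuPhos)]BF4 (1 mol%), NaOMe (10 mol%), MeOH, rt
Reagents that add atoms: none
Why: Rhodium–bisphospholane asymmetric hydrogenation of a Stobbe-type itaconate: the carboxylate chelates the metal and the ligand antipode is chosen so that hydrogen is delivered to the face that gives the 3R centre, benzyl ethers and the dihydrobenzofuran being inert to the cationic rhodium catalyst.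

Step 11
Reactants: 25 the R half-ester
Product: 27 (4R)-4-{[(2S,3R)-2-(4-benzyloxy-3-methoxyphenyl)-3-(benzyloxymethyl)-7-methoxy-2,3-dihydro-1-benzofuran-5-yl]methyl}oxolan-2-one, via hydroxy acid 26 (not isolated)
Conditions: KOH (1 equiv), EtOH; CaCl2, NaBH4, 0 °C → rt; then 2 M HCl
Reagents that add atoms: none
Why: Chemoselective borohydride reduction: Ca(BH4)2 reduces the methyl ester but not the carboxylate salt, and acidification closes the γ-lactone by Fischer-type lactonisation without touching the stereocentre.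

Step 12
Reactants: 28 4-benzyloxy-3-methoxybenzyl alcohol
Product: 30 4-benzyloxy-3-methoxybenzyl bromide, via dibromophosphite ester 29 (not isolated)
Conditions: PBr3, Et2O, 0 °C
Reagents that add atoms: phosphorus tribromide, BrP(Br)Br
Why: Alcohol-to-bromide conversion with PBr3 through the phosphite ester and SN2 displacement by bromide is standard for alkoxybenzyl alcohols.

Step 13
Reactants: 27 the R β-substituted butyrolactone; 30 4-benzyloxy-3-methoxybenzyl bromide
Product: 32 (3R,4R)-3-(4-benzyloxy-3-methoxybenzyl)-4-{[(2S,3R)-2-(4-benzyloxy-3-methoxyphenyl)-3-(benzyloxymethyl)-7-methoxy-2,3-dihydro-1-benzofuran-5-yl]methyl}oxolan-2-one, via lithium enolate 31 (not isolated)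
Conditions: LiN(i-Pr)2, THF, −78 °C; then 30, DMPU, −78 → −30 °C
Reagents that add atoms: none
Why: Lactone enolate alkylation: the benzyl bromide should approach anti to the C4 substituent, so the new C3 centre is set R by substrate control and the 3,4-trans lactone results.

Step 14
Reactants: 32 tri-O-benzyl lappaol A
Product: 33 lappaol A
Conditions: H2 (1 atm), 10% Pd/C, EtOAc–EtOH, rt
Reagents that add atoms: none
Why: Catalytic hydrogenolysis should cleave the two aryl benzyl ethers and the primary alkyl benzyl ether, and the reaction is stopped on completion because the cyclic secondary benzylic C2–O1 bond is cleaved more slowly.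

Compound list
1 | 3-methoxy-4-nitrobenzonitrile | COc1cc(C#N)ccc1[N+](=O)[O-] | starting material
2 | tert-butyl chloroacetate | ClCC(=O)OC(C)(C)C | starting material
3 | potassium σH adduct (nitronate formed by addition of the chloroester carbanion at C5 of 1) | [K+].COC1=CC(C#N)=CC(C(Cl)C(=O)OC(C)(C)C)C1=[N+]([O-])[O-] | intermediate
4 | potassium nitrobenzylic anion of 5 (nitronate form) | [K+].COC1=CC(C#N)=CC(=CC(=O)OC(C)(C)C)C1=[N+]([O-])[O-] | intermediate
5 | tert-butyl 2-(5-cyano-3-methoxy-2-nitrophenyl)acetate | COc1cc(C#N)cc(CC(=O)OC(C)(C)C)c1[N+](=O)[O-] | intermediate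
6 | 2-(5-cyano-3-methoxy-2-nitrophenyl)acetic acid | COc1cc(C#N)cc(CC(=O)O)c1[N+](=O)[O-] | intermediate
7 | (S)-4-benzyl-1,3-oxazolidin-2-one | O=C1N[C@@H](Cc2ccccc2)CO1 | starting material
8 | mixed anhydride of 6 with pivalic acid | COc1cc(C#N)cc(CC(=O)OC(=O)C(C)(C)C)c1[N+](=O)[O-] | intermediate
9 | (4S)-4-benzyl-3-[2-(5-cyano-3-methoxy-2-nitrophenyl)acetyl]-1,3-oxazolidin-2-one | COc1cc(C#N)cc(CC(=O)N2C(=O)OC[C@@H]2Cc2ccccc2)c1[N+](=O)[O-] | intermediate
10 | 4-benzyloxy-3-methoxybenzaldehyde | O=Cc1ccc(OCc2ccccc2)c(OC)c1 | starting material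
11 | Z dibutylboron enolate of 9 | COc1cc(C#N)cc(/C=C(\OB(CCCC)CCCC)N2C(=O)OC[C@@H]2Cc2ccccc2)c1[N+](=O)[O-] | intermediate
12 | dibutylboron aldolate of 13 | COc1cc(C#N)cc([C@H](C(=O)N2C(=O)OC[C@@H]2Cc2ccccc2)[C@@H](c2ccc(OCc3ccccc3)c(OC)c2)OB(CCCC)CCCC)c1[N+](=O)[O-] | intermediate
13 | (4S)-4-benzyl-3-[(2S,3S)-3-(4-benzyloxy-3-methoxyphenyl)-2-(5-cyano-3-methoxy-2-nitrophenyl)-3-hydroxypropanoyl]-1,3-oxazolidin-2-one | COc1cc(C#N)cc([C@H](C(=O)N2C(=O)OC[C@@H]2Cc2ccccc2)[C@@H](c2ccc(OCc3ccccc3)c(OC)c2)O)c1[N+](=O)[O-] | intermediate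
14 | (2S,3S)-3-(4-benzyloxy-3-methoxyphenyl)-2-(5-cyano-3-methoxy-2-nitrophenyl)-3-hydroxypropanal | COc1cc(C#N)cc([C@H](C=O)[C@@H](c2ccc(OCc3ccccc3)c(OC)c2)O)c1[N+](=O)[O-] | intermediate
15 | 3-[(1S,2R)-1-(4-benzyloxy-3-methoxyphenyl)-1,3-dihydroxypropan-2-yl]-5-methoxy-4-nitrobenzonitrile | COc1cc(C#N)cc([C@H](CO)[C@@H](c2ccc(OCc3ccccc3)c(OC)c2)O)c1[N+](=O)[O-] | intermediate
16 | 3-[(1S,2R)-3-benzyloxy-1-(4-benzyloxy-3-methoxyphenyl)-1-hydroxypropan-2-yl]-5-methoxy-4-nitrobenzonitrile | COc1cc(C#N)cc([C@H](COCc2ccccc2)[C@@H](c2ccc(OCc3ccccc3)c(OC)c2)O)c1[N+](=O)[O-] | intermediate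
17 | caesium alkoxide of 16 | [Cs+].COc1cc(C#N)cc([C@H](COCc2ccccc2)[C@@H](c2ccc(OCc3ccccc3)c(OC)c2)[O-])c1[N+](=O)[O-] | intermediate
18 | Meisenheimer adduct (caesium salt, ring oxygen and nitro group both on the future C7a, charge drawn on the nitrile) | [Cs+].COC1=CC(=C=[N-])C=C2[C@H](COCc3ccccc3)[C@@H](c3ccc(OCc4ccccc4)c(OC)c3)OC12[N+](=O)[O-] | intermediate
19 | (2S,3R)-2-(4-benzyloxy-3-methoxyphenyl)-3-(benzyloxymethyl)-7-methoxy-2,3-dihydro-1-benzofuran-5-carbonitrile | N#Cc1cc(OC)c2c(c1)[C@H](COCc1ccccc1)[C@@H](c1ccc(OCc3ccccc3)c(OC)c1)O2 | intermediate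
20 | N-(diisobutylaluminio) imine of 21 | CC(C)C[Al](CC(C)C)N=Cc1cc(OC)c2c(c1)[C@H](COCc1ccccc1)[C@@H](c1ccc(OCc3ccccc3)c(OC)c1)O2 | intermediate
21 | (2S,3R)-2-(4-benzyloxy-3-methoxyphenyl)-3-(benzyloxymethyl)-7-methoxy-2,3-dihydro-1-benzofuran-5-carbaldehyde | O=Cc1cc(OC)c2c(c1)[C@H](COCc1ccccc1)[C@@H](c1ccc(OCc3ccccc3)c(OC)c1)O2 | intermediate
22 | dimethyl succinate | COC(=O)CCC(=O)OC | starting material
23 | paraconate lactone (methyl 2-aryl-5-oxooxolane-3-carboxylate, aryl = the dihydrobenzofuran-5-yl group of 21, isomer mixture at the two lactone centres) | COC(=O)C1CC(=O)OC1c1cc(OC)c2c(c1)[C@H](COCc1ccccc1)[C@@H](c1ccc(OCc3ccccc3)c(OC)c1)O2 | intermediate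
24 | (E)-4-[(2S,3R)-2-(4-benzyloxy-3-methoxyphenyl)-3-(benzyloxymethyl)-7-methoxy-2,3-dihydro-1-benzofuran-5-yl]-3-(methoxycarbonyl)but-3-enoic acid | COC(=O)/C(CC(=O)O)=C/c1cc(OC)c2c(c1)[C@H](COCc1ccccc1)[C@@H](c1ccc(OCc3ccccc3)c(OC)c1)O2 | intermediate
25 | (3R)-4-[(2S,3R)-2-(4-benzyloxy-3-methoxyphenyl)-3-(benzyloxymethyl)-7-methoxy-2,3-dihydro-1-benzofuran-5-yl]-3-(methoxycarbonyl)butanoic acid | COC(=O)[C@@H](CC(=O)O)Cc1cc(OC)c2c(c1)[C@H](COCc1ccccc1)[C@@H](c1ccc(OCc3ccccc3)c(OC)c1)O2 | intermediate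
26 | (3R)-4-[(2S,3R)-2-(4-benzyloxy-3-methoxyphenyl)-3-(benzyloxymethyl)-7-methoxy-2,3-dihydro-1-benzofuran-5-yl]-3-(hydroxymethyl)butanoic acid | OC[C@@H](CC(=O)O)Cc1cc(OC)c2c(c1)[C@H](COCc1ccccc1)[C@@H](c1ccc(OCc3ccccc3)c(OC)c1)O2 | intermediate
27 | (4R)-4-{[(2S,3R)-2-(4-benzyloxy-3-methoxyphenyl)-3-(benzyloxymethyl)-7-methoxy-2,3-dihydro-1-benzofuran-5-yl]methyl}oxolan-2-one | O=C1C[C@@H](Cc2cc(OC)c3c(c2)[C@H](COCc2ccccc2)[C@@H](c2ccc(OCc4ccccc4)c(OC)c2)O3)CO1 | intermediate
28 | 4-benzyloxy-3-methoxybenzyl alcohol | OCc1ccc(OCc2ccccc2)c(OC)c1 | starting material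
29 | 4-benzyloxy-3-methoxybenzyl dibromophosphite | BrP(Br)OCc1ccc(OCc2ccccc2)c(OC)c1 | intermediate
30 | 4-benzyloxy-3-methoxybenzyl bromide | BrCc1ccc(OCc2ccccc2)c(OC)c1 | intermediate
31 | lithium enolate of 27 | [Li+].[O-]C1=C[C@@H](Cc2cc(OC)c3c(c2)[C@H](COCc2ccccc2)[C@@H](c2ccc(OCc4ccccc4)c(OC)c2)O3)CO1 | intermediate
32 | (3R,4R)-3-(4-benzyloxy-3-methoxybenzyl)-4-{[(2S,3R)-2-(4-benzyloxy-3-methoxyphenyl)-3-(benzyloxymethyl)-7-methoxy-2,3-dihydro-1-benzofuran-5-yl]methyl}oxolan-2-one | COc1cc(C[C@H]2C(=O)OC[C@@H]2Cc2cc(OC)c3c(c2)[C@H](COCc2ccccc2)[C@@H](c2ccc(OCc4ccccc4)c(OC)c2)O3)ccc1OCc1ccccc1 | intermediate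
33 | lappaol A, (3R,4R)-3-(4-hydroxy-3-methoxybenzyl)-4-{[(2S,3R)-2-(4-hydroxy-3-methoxyphenyl)-3-(hydroxymethyl)-7-methoxy-2,3-dihydro-1-benzofuran-5-yl]methyl}oxolan-2-one | COc1cc(C[C@H]2C(=O)OC[C@@H]2Cc2cc(OC)c3c(c2)[C@H](CO)[C@@H](c2ccc(O)c(OC)c2)O3)ccc1O | target

Total step count: 14. Longest linear sequence: 13 steps (steps 1 to 11, 13 and 14); step 12 is a one-step side branch.

Steps most likely to fail

Step 7. Ring closure may be outrun by deprotonation at the nitrobenzylic C–H (epimerisation at the future C3) or by retro-addition of the alkoxide with C–C cleavage, or the nitrile alone may activate the nitro-bearing carbon too weakly. The fallback forms the same O1–C7a bond by copper catalysis and sets out from 16. Reduction of the nitro group with Zn in AcOH/EtOH should give 4-amino-3-[(1S,2R)-3-benzyloxy-1-(4-benzyloxy-3-methoxyphenyl)-1-hydroxypropan-2-yl]-5-methoxybenzonitrile F1. Diazotisation (NaNO2, aq. HCl, MeCN, 0 °C) gives the arenediazonium chloride F2, and KI turns it into 3-[(1S,2R)-3-benzyloxy-1-(4-benzyloxy-3-methoxyphenyl)-1-hydroxypropan-2-yl]-4-iodo-5-methoxybenzonitrile F3 (Sandmeyer-type iodination). An intramolecular Ullmann etherification (CuI, 1,10-phenanthroline, Cs2CO3, toluene, 110 °C), which needs no strongly basic alkoxide and no electron-poor arene, then closes the ring and comes back to the route at 19.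

Step 4. The strongly stabilised enolate of the nitroarylacetyl imide may add slowly and reversibly to the electron-rich aldehyde, so that retro-aldol equilibration erodes the syn selectivity. The fallback sets the carbinol centre by reduction instead of C–C bond formation and sets out from acid 6. Esterification (Me3SiCHN2, MeOH–toluene) gives methyl 2-(5-cyano-3-methoxy-2-nitrophenyl)acetate F4. C-Acylation with 4-benzyloxy-3-methoxybenzoyl chloride (MgCl2, Et3N, MeCN) gives methyl 3-(4-benzyloxy-3-methoxyphenyl)-2-(5-cyano-3-methoxy-2-nitrophenyl)-3-oxopropanoate F5. Noyori–Ikariya transfer hydrogenation with dynamic kinetic resolution (RuCl(p-cymene)[(S,S)-TsDPEN], HCO2H–Et3N) should reduce the ketone to the 3S carbinol while the acidic C2 centre equilibrates; the syn isomer, methyl (2S,3S)-3-(4-benzyloxy-3-methoxyphenyl)-2-(5-cyano-3-methoxy-2-nitrophenyl)-3-hydroxypropanoate F6, is expected. LiBH4 in THF then reduces the ester and comes back to the route at diol 15.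

Step 6. Benzylation may spill over to the secondary hydroxyl, or silver oxide may trigger early ring closure through the primary oxygen. The fallback uses a sterically selected, acid-labile cap and moves the benzylation behind the ring closure; it sets out from 15. TrCl in pyridine should tritylate the primary hydroxyl only, giving 3-[(1S,2R)-1-(4-benzyloxy-3-methoxyphenyl)-1-hydroxy-3-(trityloxy)propan-2-yl]-5-methoxy-4-nitrobenzonitrile F7. The ring closure of step 7 (Cs2CO3, DMF) gives (2S,3R)-2-(4-benzyloxy-3-methoxyphenyl)-7-methoxy-3-(trityloxymethyl)-2,3-dihydro-1-benzofuran-5-carbonitrile F8. Detritylation (TsOH cat., MeOH–CH2Cl2) gives (2S,3R)-2-(4-benzyloxy-3-methoxyphenyl)-3-(hydroxymethyl)-7-methoxy-2,3-dihydro-1-benzofuran-5-carbonitrile F9. With the nitro group gone, benzylation with NaH and BnBr in THF is safe and comes back to the route at 19.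

Further compounds
F1 | step 7 | 4-amino-3-[(1S,2R)-3-benzyloxy-1-(4-benzyloxy-3-methoxyphenyl)-1-hydroxypropan-2-yl]-5-methoxybenzonitrile | COc1cc(C#N)cc([C@H](COCc2ccccc2)[C@@H](c2ccc(OCc3ccccc3)c(OC)c2)O)c1N
F2 | step 7 | 2-[(1S,2R)-3-benzyloxy-1-(4-benzyloxy-3-methoxyphenyl)-1-hydroxypropan-2-yl]-4-cyano-6-methoxybenzenediazonium chloride | COc1cc(C#N)cc([C@H](COCc2ccccc2)[C@@H](c2ccc(OCc3ccccc3)c(OC)c2)O)c1[N+]#N.[Cl-]
F3 | step 7 | 3-[(1S,2R)-3-benzyloxy-1-(4-benzyloxy-3-methoxyphenyl)-1-hydroxypropan-2-yl]-4-iodo-5-methoxybenzonitrile | COc1cc(C#N)cc([C@H](COCc2ccccc2)[C@@H](c2ccc(OCc3ccccc3)c(OC)c2)O)c1I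
F4 | step 4 | methyl 2-(5-cyano-3-methoxy-2-nitrophenyl)acetate | COc1cc(C#N)cc(CC(=O)OC)c1[N+](=O)[O-]
F5 | step 4 | methyl 3-(4-benzyloxy-3-methoxyphenyl)-2-(5-cyano-3-methoxy-2-nitrophenyl)-3-oxopropanoate | COc1cc(C#N)cc(C(C(=O)OC)C(=O)c2ccc(OCc3ccccc3)c(OC)c2)c1[N+](=O)[O-]
F6 | step 4 | methyl (2S,3S)-3-(4-benzyloxy-3-methoxyphenyl)-2-(5-cyano-3-methoxy-2-nitrophenyl)-3-hydroxypropanoate | COc1cc(C#N)cc([C@H](C(=O)OC)[C@@H](c2ccc(OCc3ccccc3)c(OC)c2)O)c1[N+](=O)[O-]
F7 | step 6 | 3-[(1S,2R)-1-(4-benzyloxy-3-methoxyphenyl)-1-hydroxy-3-(trityloxy)propan-2-yl]-5-methoxy-4-nitrobenzonitrile | COc1cc(C#N)cc([C@H](COC(c2ccccc2)(c2ccccc2)c2ccccc2)[C@@H](c2ccc(OCc3ccccc3)c(OC)c2)O)c1[N+](=O)[O-]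
F8 | step 6 | (2S,3R)-2-(4-benzyloxy-3-methoxyphenyl)-7-methoxy-3-(trityloxymethyl)-2,3-dihydro-1-benzofuran-5-carbonitrile | N#Cc1cc(OC)c2c(c1)[C@H](COC(c1ccccc1)(c1ccccc1)c1ccccc1)[C@@H](c1ccc(OCc3ccccc3)c(OC)c1)O2
F9 | step 6 | (2S,3R)-2-(4-benzyloxy-3-methoxyphenyl)-3-(hydroxymethyl)-7-methoxy-2,3-dihydro-1-benzofuran-5-carbonitrile | N#Cc1cc(OC)c2c(c1)[C@H](CO)[C@@H](c1ccc(OCc3ccccc3)c(OC)c1)O2
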